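The dihydrofuran ring (ring B: O1, C2, C3, C3a, C7a) is disconnected at O1–C2 and at the bond from C3 to its hydroxymethyl carbon. The route exploits that O1 and this carbon sit on the adjacent atoms C2 and C3, which together are the alkene of an (E)-2-hydroxystilbene. One palladium-catalysed oxycarbonylation adds the phenol oxygen to C2 and a methoxycarbonyl group to C3, closing ring B and setting both stereocentres. The precursor is the Heck product of 5-iodovanillin and 3,4-dimethoxystyrene; its C5 carbon is kept as the aldehyde, so that after the key step a Wittig reaction and one hydride reduction finish the target.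

Key step: step 2

Labels: atom numbers are those of 2,3-dihydro-1-benzofuran; ring A is the benzo ring, ring B the dihydrofuran ring, ring C the 3,4-dimethoxyphenyl ring.

Design remark: C5 carries a formyl group, a spectator in the key step, at the oxidation level the Wittig step needs; an ester there would cost a reduction and a re-oxidation, and the carbon skeleton is unchanged.

Assumption: the sense of induction of the bis(oxazoline) in this endo closure cannot be predicted, so Ph-box, 2,2'-(propane-2,2-diyl)bis(4-phenyl-4,5-dihydro-1,3-oxazole), is taken as whichever of its two commercial antipodes leads to the 2S series; the kinetic product is assumed to contain the cis C3 epimer 4.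

Descriptor remark: C3 is 3S in esters 5 and 7 and 3R in target 8 only because the CIP priorities change on reduction; the trans geometry is the same.

Step 1
Reactants: 1 5-iodovanillin (4-hydroxy-3-iodo-5-methoxybenzaldehyde); 2 3,4-dimethoxystyrene
Product: 3 3-[(E)-2-(3,4-dimethoxyphenyl)ethenyl]-4-hydroxy-5-methoxybenzaldehyde
Conditions: Pd(OAc)2 (5 mol %), P(o-tol)3 (10 mol %), Et3N (3 equiv), DMF, 90 °C
Reagents that add atoms: none
Why: Mizoroki–Heck reaction, in which oxidative addition of the aryl iodide, syn insertion at the terminal styrene carbon and syn β-hydride elimination should give the (E)-stilbene, the free phenol and the aldehyde being spectators; no stereocentre is formed.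

Step 2
Reactants: 3 3-[(E)-2-(3,4-dimethoxyphenyl)ethenyl]-4-hydroxy-5-methoxybenzaldehyde
Product: 5 methyl (2S,3S)-2-(3,4-dimethoxyphenyl)-5-formyl-7-methoxy-2,3-dihydro-1-benzofuran-3-carboxylate (trans), via cis ester 4 (not isolated)
Conditions: Pd(OCOCF3)2 (10 mol %), Ph-box (12 mol %, using the enantiomer that gives 5), p-benzoquinone (2 equiv), CO (1 atm), MeOH/CH2Cl2 (1:4), 0 °C → rt; dilute HCl wash; then NaOMe (0.2 equiv), MeOH, 0 °C → rt on the crude
Reagents that add atoms: carbon monoxide, [C-]#[O+]; methanol, CO
Why: Proposed new method: cationic divalent palladium bound to the bis(oxazoline) coordinates the stilbene alkene; the electron-rich ring C lets the complex slip toward a benzylic cation at C2, which the ortho phenol oxygen captures, and the C3–Pd bond so formed inserts CO to an acylpalladium that methanol cleaves to the ester, after which benzoquinone returns zerovalent palladium to the divalent state. The closest known reaction types are the enantioselective Wacker-type cyclisation–methoxycarbonylation cascades of alkenyl phenols under this catalyst system, which close rings in the exo mode, and the oxidative cyclisation of 2-hydroxystilbenes to 2-arylbenzofurans by divalent palladium, which is the same oxypalladation without CO capture. Ring B closes in the 5-endo-trig mode, acceptable here because the oxygen attacks a metal-bound alkene with carbocation character at C2 and not a free alkene. C2 is set by the chiral ligand, which decides the alkene face that carries palladium and hence the face that oxygen attacks; C3 is set first by the syn or anti course of oxypalladation (CO insertion with retention) and then, in the NaOMe stir, by thermodynamic control from C2, which turns whatever cis ester 4 has formed into trans ester 5. The step needs CO insertion to beat β-hydride elimination to the achiral 2-arylbenzofuran: the substrate offers a single β-hydrogen (H2, since C3a is aromatic), which is trans to palladium after syn addition and, after anti addition, is denied a vacant cis site by the chelating ligand and CO at low temperature. The formyl group para to the phenol oxygen keeps ring A too electron-poor to be oxidised by benzoquinone.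

Step 3
Reactants: 5 methyl (2S,3S)-2-(3,4-dimethoxyphenyl)-5-formyl-7-methoxy-2,3-dihydro-1-benzofuran-3-carboxylate; 6 methyl (triphenylphosphoranylidene)acetate
Product: 7 methyl (2S,3S)-2-(3,4-dimethoxyphenyl)-7-methoxy-5-[(E)-3-methoxy-3-oxoprop-1-en-1-yl]-2,3-dihydro-1-benzofuran-3-carboxylate
Conditions: toluene, 80 °C
Reagents that add atoms: none
Why: Wittig olefination of the aryl aldehyde with a stabilised ylide should give the (E)-cinnamate under thermodynamic control of the oxaphosphetane pathway, and the ylide is too weakly basic to disturb C3, which already holds the more stable trans arrangement.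

Step 4
Reactants: 7 methyl (2S,3S)-2-(3,4-dimethoxyphenyl)-7-methoxy-5-[(E)-3-methoxy-3-oxoprop-1-en-1-yl]-2,3-dihydro-1-benzofuran-3-carboxylate
Product: 8 hierochin B, (E)-3-[(2S,3R)-2-(3,4-dimethoxyphenyl)-3-(hydroxymethyl)-7-methoxy-2,3-dihydro-1-benzofuran-5-yl]prop-2-en-1-ol
Conditions: iBu2AlH (6 equiv), CH2Cl2, −78 → 0 °C; aq. potassium sodium tartrate
Reagents that add atoms: none
Why: Hydride reduction with iBu2AlH should take the saturated C3 ester and, by 1,2-addition, the conjugated ester to the two primary alcohols in one operation, leaving both stereocentres and the (E)-alkene untouched.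

Compound list
1 | 5-iodovanillin (4-hydroxy-3-iodo-5-methoxybenzaldehyde) | COc1cc(C=O)cc(I)c1O | starting material
2 | 3,4-dimethoxystyrene | C=Cc1ccc(OC)c(OC)c1 | starting material
3 | 3-[(E)-2-(3,4-dimethoxyphenyl)ethenyl]-4-hydroxy-5-methoxybenzaldehyde | COc1cc(C=O)cc(/C=C/c2ccc(OC)c(OC)c2)c1O | intermediate
4 | methyl (2S,3R)-2-(3,4-dimethoxyphenyl)-5-formyl-7-methoxy-2,3-dihydro-1-benzofuran-3-carboxylate (cis, not isolated) | COc1ccc([C@H]2Oc3c(OC)cc(C=O)cc3[C@H]2C(=O)OC)cc1OC | intermediate
5 | methyl (2S,3S)-2-(3,4-dimethoxyphenyl)-5-formyl-7-methoxy-2,3-dihydro-1-benzofuran-3-carboxylate (trans) | COc1ccc([C@H]2Oc3c(OC)cc(C=O)cc3[C@@H]2C(=O)OC)cc1OC | intermediate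
6 | methyl (triphenylphosphoranylidene)acetate | COC(=O)C=P(c1ccccc1)(c1ccccc1)c1ccccc1 | starting material
7 | methyl (2S,3S)-2-(3,4-dimethoxyphenyl)-7-methoxy-5-[(E)-3-methoxy-3-oxoprop-1-en-1-yl]-2,3-dihydro-1-benzofuran-3-carboxylate | COc1ccc([C@H]2Oc3c(OC)cc(/C=C/C(=O)OC)cc3[C@@H]2C(=O)OC)cc1OC | intermediate
8 | hierochin B, (E)-3-[(2S,3R)-2-(3,4-dimethoxyphenyl)-3-(hydroxymethyl)-7-methoxy-2,3-dihydro-1-benzofuran-5-yl]prop-2-en-1-ol | COc1ccc([C@H]2Oc3c(OC)cc(/C=C/CO)cc3[C@@H]2CO)cc1OC | target

Total step count: 4
Longest linear sequence: 4 steps (1 → 3 → 5 → 7 → 8)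

Steps most likely to fail

Step 2. Three processes could defeat it:
- β-hydride elimination from the C3 alkylpalladium could outrun CO insertion and aromatise ring B.
- The ligand could discriminate the alkene faces poorly in an endo closure.
- Methanol could compete with the weakly nucleophilic phenol for the palladium-bound alkene.

Reversible acetalisation of the aldehyde in methanol is a lesser concern that the acidic wash should undo.

The fallback uses known chemistry, sets out from 1 and rejoins the route at 7. Ring B is closed at C2–C3 by carbenoid C–H insertion. Compound 1 is O-alkylated with 3,4-dimethoxybenzyl chloride (K2CO3, DMF, 60 °C) to give 4-[(3,4-dimethoxyphenyl)methoxy]-3-iodo-5-methoxybenzaldehyde F1. The aldehyde, which would not survive a carbenoid, is converted first by Wittig reaction with 6 (toluene, 80 °C) into methyl (E)-3-{4-[(3,4-dimethoxyphenyl)methoxy]-3-iodo-5-methoxyphenyl}prop-2-enoate F2. Cross-coupling of the aryl iodide with methyl diazoacetate with retention of the diazo group (Pd(PPh3)4, Ag2CO3, Et3N, toluene, rt) should give methyl 2-diazo-2-{2-[(3,4-dimethoxyphenyl)methoxy]-3-methoxy-5-[(E)-3-methoxy-3-oxoprop-1-en-1-yl]phenyl}acetate F3. The chiral dirhodium tetracarboxylate Rh2(R-PTTL)4, dirhodium tetrakis[N-phthaloyl-(R)-tert-leucinate], or its enantiomer if that is what leads to the 2S series, in toluene at −60 °C should insert the carbenoid into the activated benzylic C–H bond of the ether. This 1,5-insertion is expected to give the cis ester methyl (2S,3R)-2-(3,4-dimethoxyphenyl)-7-methoxy-5-[(E)-3-methoxy-3-oxoprop-1-en-1-yl]-2,3-dihydro-1-benzofuran-3-carboxylate F4. NaOMe in MeOH then epimerises C3 and should deliver 7.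

Step 1. The coupling could be slow or unselective: the phenoxide may bind palladium, the electron-rich styrene may be arylated at its internal carbon, and the styrene may oligomerise at the reaction temperature.

The fallback sets out from 2 and rejoins at 3. Cross-metathesis of 2 with vinylboronic acid pinacol ester (second-generation Grubbs catalyst, CH2Cl2, 40 °C) should give (E)-2-[2-(3,4-dimethoxyphenyl)ethenyl]-4,4,5,5-tetramethyl-1,3,2-dioxaborolane F5. Suzuki–Miyaura coupling of this with 1 (Pd(PPh3)4, K2CO3, dioxane/H2O, 80 °C) fixes both the site of C–C bond formation and the (E) geometry and should give 3.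

Step 4. The two esters may be reduced at different rates. The C3 ester could then linger at the aldehyde stage, where epimerisation at C3 or β-elimination of O1 with ring opening is possible. The cinnamate could also suffer partial conjugate reduction.

The fallback sets out from 5 and rejoins at 8, separating the two reductions. LiBH4 (THF/MeOH, 0 °C → rt) reduces the aldehyde and the C3 ester of 5 to [(2S,3R)-2-(3,4-dimethoxyphenyl)-7-methoxy-2,3-dihydro-1-benzofuran-3,5-diyl]dimethanol F6. MnO2 (CH2Cl2, rt) oxidises only the benzylic alcohol to (2S,3R)-2-(3,4-dimethoxyphenyl)-3-(hydroxymethyl)-7-methoxy-2,3-dihydro-1-benzofuran-5-carbaldehyde F7. Wittig reaction with 6 gives methyl (E)-3-[(2S,3R)-2-(3,4-dimethoxyphenyl)-3-(hydroxymethyl)-7-methoxy-2,3-dihydro-1-benzofuran-5-yl]prop-2-enoate F8. iBu2AlH (CH2Cl2, −78 °C) then reduces the single conjugated ester to 8.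

Further compounds
F1 | step 2 | 4-[(3,4-dimethoxyphenyl)methoxy]-3-iodo-5-methoxybenzaldehyde | COc1ccc(COc2c(I)cc(C=O)cc2OC)cc1OC
F2 | step 2 | methyl (E)-3-{4-[(3,4-dimethoxyphenyl)methoxy]-3-iodo-5-methoxyphenyl}prop-2-enoate | COc1ccc(COc2c(I)cc(/C=C/C(=O)OC)cc2OC)cc1OC
F3 | step 2 | methyl 2-diazo-2-{2-[(3,4-dimethoxyphenyl)methoxy]-3-methoxy-5-[(E)-3-methoxy-3-oxoprop-1-en-1-yl]phenyl}acetate | COc1ccc(COc2c(C(=[N+]=[N-])C(=O)OC)cc(/C=C/C(=O)OC)cc2OC)cc1OC
F4 | step 2 | methyl (2S,3R)-2-(3,4-dimethoxyphenyl)-7-methoxy-5-[(E)-3-methoxy-3-oxoprop-1-en-1-yl]-2,3-dihydro-1-benzofuran-3-carboxylate (cis) | COc1ccc([C@H]2Oc3c(OC)cc(/C=C/C(=O)OC)cc3[C@H]2C(=O)OC)cc1OC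
F5 | step 1 | (E)-2-[2-(3,4-dimethoxyphenyl)ethenyl]-4,4,5,5-tetramethyl-1,3,2-dioxaborolane | COc1ccc(/C=C/B2OC(C)(C)C(C)(C)O2)cc1OC
F6 | step 4 | [(2S,3R)-2-(3,4-dimethoxyphenyl)-7-methoxy-2,3-dihydro-1-benzofuran-3,5-diyl]dimethanol | COc1ccc([C@H]2Oc3c(OC)cc(CO)cc3[C@@H]2CO)cc1OC
F7 | step 4 | (2S,3R)-2-(3,4-dimethoxyphenyl)-3-(hydroxymethyl)-7-methoxy-2,3-dihydro-1-benzofuran-5-carbaldehyde | COc1ccc([C@H]2Oc3c(OC)cc(C=O)cc3[C@@H]2CO)cc1OC
F8 | step 4 | methyl (E)-3-[(2S,3R)-2-(3,4-dimethoxyphenyl)-3-(hydroxymethyl)-7-methoxy-2,3-dihydro-1-benzofuran-5-yl]prop-2-enoate | COc1ccc([C@H]2Oc3c(OC)cc(/C=C/C(=O)OC)cc3[C@@H]2CO)cc1OC
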